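**Retrosynthetic overview**
- Last bond: stearate on the primary alcohol. Before it: desilylation and ring-closing metathesis at the Z C6=C7 alkene, which closes the nine-membered carbocycle (ring B).
- The penta-1,4-dien-2-yl arm comes from a 3-acetyl group (kinetic enol triflate, then allyl Stille coupling). The 3-acetyloxolane (ring A) comes from an α-methylene-γ-butyrolactone by MeLi addition and an oxa-Michael ring switch.
- Key bond, oxolane C4–C5 (C10a–C1 of the target): the β-carbon of an acrylate unit, made nucleophilic as an allylchromium (homoenolate-type d3) reagent, attacks the carbonyl carbon of a dienyl ketone. This sets the tertiary and the quaternary stereocentre together.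
- Fragments: a Morita–Baylis–Hillman bromide from (S)-linalool (supplies the C8 carbinol) and a dienone from silyloxyacetone and 3-methylbut-2-enal.
- Ring order: γ-lactone (temporary) → oxolane ring A → cyclononene ring B.

Assumption: (S)-(+)-linalool of high enantiomeric purity is taken as a purchasable starting material.

**Route**

Step 1
Reactants: 1 (S)-(+)-linalool [(3S)-3,7-dimethylocta-1,6-dien-3-ol]
Product: 2 triethyl{[(3S)-3,7-dimethylocta-1,6-dien-3-yl]oxy}silane
Conditions: TESOTf, 2,6-lutidine, CH2Cl2, −78 → 0 °C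
Reagents that add atoms: triethylsilyl trifluoromethanesulfonate, CC[Si](CC)(CC)OS(=O)(=O)C(F)(F)F
Why: Silyl triflate silylation (protection) caps the hindered tertiary allylic alcohol so that the aldehyde made next cannot close to a lactol and the alcohol survives the organometallic steps, with the C3 stereocentre untouched.

Step 2
Reactants: 2 triethyl{[(3S)-3,7-dimethylocta-1,6-dien-3-yl]oxy}silane
Product: 4 (4S)-4-methyl-4-(triethylsilyloxy)hex-5-enal, via secondary ozonide 3 (not isolated)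
Conditions: O3, CH2Cl2, −78 °C (Sudan Red 7B end point); then PPh3, −78 → 23 °C
Reagents that add atoms: ozone, [O-][O+]=O
Why: Ozonolysis with reductive work-up cleaves the electron-rich trisubstituted alkene much faster than the hindered monosubstituted vinyl group, so stopping at the indicator end point gives the aldehyde selectively.

Step 3
Reactants: 4 (4S)-4-methyl-4-(triethylsilyloxy)hex-5-enal + 5 methyl acrylate
Product: 6 methyl (6S)-3-hydroxy-6-methyl-2-methylidene-6-(triethylsilyloxy)oct-7-enoate (both C3 epimers)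
Conditions: DABCO (1 equiv), 5 (3 equiv), MeOH (trace), 23 °C, 5–7 d
Reagents that add atoms: none
Why: Morita–Baylis–Hillman reaction of an unhindered aliphatic aldehyde gives the adduct, whose new carbinol centre forms as a mixture that does not matter because it is erased in the next step.

Step 4
Reactants: 6 methyl (6S)-3-hydroxy-6-methyl-2-methylidene-6-(triethylsilyloxy)oct-7-enoate
Product: 8 methyl (2Z,6S)-2-(bromomethyl)-6-methyl-6-(triethylsilyloxy)octa-2,7-dienoate, via allylic mesylate 7 (not isolated)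
Conditions: MsCl, Et3N, CH2Cl2, −20 °C; then LiBr, THF, 0 → 23 °C
Reagents that add atoms: lithium bromide, [Li+].[Br-]
Why: Mesylation followed by SN2′ displacement with bromide (allylic transposition of a Morita–Baylis–Hillman adduct) gives the thermodynamically preferred (Z)-2-(bromomethyl)enoate under conditions that leave the TES ether alone.

Step 5
Reactants: 9 1-(tert-butyldimethylsilyloxy)propan-2-one + 10 3-methylbut-2-enal
Product: 13 (3E)-1-(tert-butyldimethylsilyloxy)-6-methylhepta-3,5-dien-2-one, via lithium aldolate 11 (not isolated), via mesylate 12 (not isolated)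
Conditions: LiN(i-Pr)2, THF, −78 °C; 10, −78 °C; then MsCl, −78 → 0 °C; Et3N, 23 °C
Reagents that add atoms: none
Why: Kinetic deprotonation on the methyl side (away from the α-oxygen), 1,2-aldol addition to the enal and E1cB loss of mesylate (aldol condensation) give the conjugated (E)-dienone.

Step 6
Reactants: 8 methyl (2Z,6S)-2-(bromomethyl)-6-methyl-6-(triethylsilyloxy)octa-2,7-dienoate + 13 (3E)-1-(tert-butyldimethylsilyloxy)-6-methylhepta-3,5-dien-2-one
Product: 16 (4S,5R)-5-[(tert-butyldimethylsilyloxy)methyl]-3-methylidene-5-[(1E)-4-methylpenta-1,3-dienyl]-4-[(3S)-3-methyl-3-(triethylsilyloxy)pent-4-enyl]oxolan-2-one, via allylchromium reagent 14 (not isolated), via chromium alkoxide 15 (not isolated)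
Conditions: CrCl2 (3 equiv), chiral bis(oxazolinyl)carbazole ligand (matched enantiomer, 3.2 equiv), i-Pr2NEt (3.2 equiv), THF, 23 °C; then 13 and 8, 0 → 30 °C, 24 h; aq. NaHCO3
Reagents that add atoms: none
Why: Proposed new method: two equivalents of divalent chromium reduce the allylic bromide, whose acrylate β-carbon is normally an electrophile, to a nucleophilic allylchromium reagent (trivalent chromium, a homoenolate-type d3 equivalent) that adds through its γ-carbon to the ketone carbonyl (1,2- and not 1,4-addition) in a Zimmerman–Traxler chair with the side chain pseudo-equatorial (anti) and the planar dienyl pseudo-equatorial while the silyloxymethyl arm lies next to chromium, so that C4 and the quaternary C5 are set together as 4S,5R once the ligand selects one enantiomeric chair (its antipode would give 4R,5S), after which the alkoxide lactonises on the ester; the closest known reactions are the Nozaki–Hiyama–Kishi-type 2-(alkoxycarbonyl)allylation of aldehydes to α-methylene-γ-butyrolactones and the ligand-controlled chromium allylation of ketones.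

Step 7
Reactants: 16 (4S,5R)-5-[(tert-butyldimethylsilyloxy)methyl]-3-methylidene-5-[(1E)-4-methylpenta-1,3-dienyl]-4-[(3S)-3-methyl-3-(triethylsilyloxy)pent-4-enyl]oxolan-2-one
Product: 19 1-{(3S,4S,5R)-5-[(tert-butyldimethylsilyloxy)methyl]-5-[(1E)-4-methylpenta-1,3-dienyl]-4-[(3S)-3-methyl-3-(triethylsilyloxy)pent-4-enyl]oxolan-3-yl}ethan-1-one, via lactol 17 (not isolated), via hydroxy enone 18 (not isolated)
Conditions: MeLi (1.05 equiv), THF, −78 °C, 30 min; then t-BuOH (3 equiv), −78 → 23 °C, 12 h; H2O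
Reagents that add atoms: methyllithium, [Li]C
Why: Proposed new method: MeLi adds once to the lactone carbonyl at −78 °C (lactone-to-lactol addition), the lactolate opens on warming to the tertiary alkoxide and an α-methylene ketone, and the alkoxide closes on the exocyclic methylene by oxa-Michael addition (5-endo-trig with the acceptor group outside the forming ring, as in the known base-mediated cyclisation of γ-hydroxy vinyl sulfones to oxolanes) while the lactol is only a reversible side equilibrium, and LiO-t-Bu/t-BuOH then equilibrates the enolisable C3 to the more stable 3,4-trans ketone (3S).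

Step 8
Reactants: 19 1-{(3S,4S,5R)-5-[(tert-butyldimethylsilyloxy)methyl]-5-[(1E)-4-methylpenta-1,3-dienyl]-4-[(3S)-3-methyl-3-(triethylsilyloxy)pent-4-enyl]oxolan-3-yl}ethan-1-one
Product: 21 1-{(3S,4S,5R)-5-[(tert-butyldimethylsilyloxy)methyl]-5-[(1E)-4-methylpenta-1,3-dienyl]-4-[(3S)-3-methyl-3-(triethylsilyloxy)pent-4-enyl]oxolan-3-yl}ethenyl trifluoromethanesulfonate, via potassium enolate 20 (not isolated)
Conditions: KN(SiMe3)2, THF, −78 °C; then PhNTf2, −78 → −20 °C
Reagents that add atoms: N-phenylbis(trifluoromethanesulfonimide), O=S(=O)(N(c1ccccc1)S(=O)(=O)C(F)(F)F)C(F)(F)F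
Why: Kinetic enolisation of a methyl ketone toward the unhindered methyl group and O-triflation (enol triflate formation) proceed at −78 °C without touching the tertiary α-hydrogen, so C3 is not epimerised and the ring oxygen is not expelled.

Step 9
Reactants: 21 1-{(3S,4S,5R)-5-[(tert-butyldimethylsilyloxy)methyl]-5-[(1E)-4-methylpenta-1,3-dienyl]-4-[(3S)-3-methyl-3-(triethylsilyloxy)pent-4-enyl]oxolan-3-yl}ethenyl trifluoromethanesulfonate
Product: 22 tert-butyl(dimethyl){[(2R,3S,4R)-3-[(3S)-3-methyl-3-(triethylsilyloxy)pent-4-enyl]-2-[(1E)-4-methylpenta-1,3-dienyl]-4-(penta-1,4-dien-2-yl)oxolan-2-yl]methoxy}silane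
Conditions: allyltributylstannane (1.5 equiv), Pd(PPh3)4 (5 mol %), LiCl (3 equiv), THF, 60 °C
Reagents that add atoms: allyltributylstannane, C=CC[Sn](CCCC)(CCCC)CCCC
Why: Stille coupling of an alkenyl triflate with an allylstannane (zerovalent palladium, chloride-assisted transmetallation) gives the skipped 1,4-diene directly and involves no stereocentre.

Step 10
Reactants: 22 tert-butyl(dimethyl){[(2R,3S,4R)-3-[(3S)-3-methyl-3-(triethylsilyloxy)pent-4-enyl]-2-[(1E)-4-methylpenta-1,3-dienyl]-4-(penta-1,4-dien-2-yl)oxolan-2-yl]methoxy}silane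
Product: 23 (3S)-5-[(2R,3S,4R)-2-(hydroxymethyl)-2-[(1E)-4-methylpenta-1,3-dienyl]-4-(penta-1,4-dien-2-yl)oxolan-3-yl]-3-methylpent-1-en-3-ol
Conditions: Bu4NF (3 equiv), THF, 0 → 40 °C
Reagents that add atoms: none
Why: Fluoride-mediated desilylation removes the primary TBS and the tertiary TES ether under basic conditions that the acid-labile tertiary dienylic ether tolerates.

Step 11
Reactants: 23 (3S)-5-[(2R,3S,4R)-2-(hydroxymethyl)-2-[(1E)-4-methylpenta-1,3-dienyl]-4-(penta-1,4-dien-2-yl)oxolan-3-yl]-3-methylpent-1-en-3-ol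
Product: 24 (1R,3aR,6Z,8S,10aS)-1-(hydroxymethyl)-8-methyl-4-methylidene-1-[(1E)-4-methylpenta-1,3-dienyl]-3,3a,4,5,8,9,10,10a-octahydro-1H-cyclonona[c]furan-8-ol
Conditions: second-generation Hoveyda–Grubbs catalyst (10 mol %), toluene (1 mM), 80 °C, argon sparge
Reagents that add atoms: none
Why: Ring-closing metathesis starts at the unhindered allyl terminus and closes on the vinyl carbinol (helped by the free allylic hydroxyl) between the two trans-disposed arms of ring A, the nine-membered ring can hold only the Z alkene, and high dilution suppresses dimers.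

Step 12
Reactants: 24 (1R,3aR,6Z,8S,10aS)-1-(hydroxymethyl)-8-methyl-4-methylidene-1-[(1E)-4-methylpenta-1,3-dienyl]-3,3a,4,5,8,9,10,10a-octahydro-1H-cyclonona[c]furan-8-ol + 25 octadecanoyl chloride
Product: 26 CNP0274030.1, [(1R,3aR,6Z,8S,10aS)-8-hydroxy-8-methyl-4-methylidene-1-[(1E)-4-methylpenta-1,3-dienyl]-3,3a,4,5,8,9,10,10a-octahydro-1H-cyclonona[c]furan-1-yl]methyl octadecanoate
Conditions: 25 (1.1 equiv), pyridine, DMAP (5 mol %), CH2Cl2, 0 → 23 °C
Reagents that add atoms: none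
Why: Acyl chloride esterification with DMAP catalysis acylates the primary alcohol selectively because the tertiary allylic alcohol is inert under these conditions.

**Compound list**

1 | (S)-(+)-linalool, (3S)-3,7-dimethylocta-1,6-dien-3-ol | C=C[C@@](C)(O)CCC=C(C)C | starting material
2 | triethyl{[(3S)-3,7-dimethylocta-1,6-dien-3-yl]oxy}silane | C=C[C@@](C)(O[Si](CC)(CC)CC)CCC=C(C)C | intermediate
3 | 3,3-dimethyl-5-[(3S)-3-methyl-3-(triethylsilyloxy)pent-4-enyl]-1,2,4-trioxolane (secondary ozonide) | C=C[C@@](C)(O[Si](CC)(CC)CC)CCC1OOC(C)(C)O1 | intermediate (not isolated)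
4 | (4S)-4-methyl-4-(triethylsilyloxy)hex-5-enal | C=C[C@@](C)(O[Si](CC)(CC)CC)CCC=O | intermediate
5 | methyl acrylate | C=CC(=O)OC | starting material
6 | methyl (6S)-3-hydroxy-6-methyl-2-methylidene-6-(triethylsilyloxy)oct-7-enoate (both C3 epimers) | C=C[C@@](C)(O[Si](CC)(CC)CC)CCC(O)C(=C)C(=O)OC | intermediate
7 | methyl (6S)-3-(methanesulfonyloxy)-6-methyl-2-methylidene-6-(triethylsilyloxy)oct-7-enoate | C=C[C@@](C)(O[Si](CC)(CC)CC)CCC(OS(C)(=O)=O)C(=C)C(=O)OC | intermediate (not isolated)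
8 | methyl (2Z,6S)-2-(bromomethyl)-6-methyl-6-(triethylsilyloxy)octa-2,7-dienoate | C=C[C@@](C)(O[Si](CC)(CC)CC)CC/C=C(\CBr)C(=O)OC | intermediate
9 | 1-(tert-butyldimethylsilyloxy)propan-2-one | CC(=O)CO[Si](C)(C)C(C)(C)C | starting material
10 | 3-methylbut-2-enal | CC(C)=CC=O | starting material
11 | 1-(tert-butyldimethylsilyloxy)-4-hydroxy-6-methylhept-5-en-2-one (racemic, formed as its lithium alkoxide) | CC(C)=CC(O)CC(=O)CO[Si](C)(C)C(C)(C)C | intermediate (not isolated)
12 | 1-(tert-butyldimethylsilyloxy)-6-methyl-2-oxohept-5-en-4-yl methanesulfonate | CC(C)=CC(OS(C)(=O)=O)CC(=O)CO[Si](C)(C)C(C)(C)C | intermediate (not isolated)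
13 | (3E)-1-(tert-butyldimethylsilyloxy)-6-methylhepta-3,5-dien-2-one | CC(C)=C/C=C/C(=O)CO[Si](C)(C)C(C)(C)C | intermediate
14 | [(6S)-2-(methoxycarbonyl)-6-methyl-6-(triethylsilyloxy)octa-2,7-dien-1-yl]chromium dichloride (trivalent chromium, chiral ligand not drawn) | C=C[C@@](C)(O[Si](CC)(CC)CC)CCC=C(C[Cr](Cl)Cl)C(=O)OC | intermediate (not isolated)
15 | methyl (3S,4R,5E)-4-[(tert-butyldimethylsilyloxy)methyl]-4-hydroxy-8-methyl-3-[(3S)-3-methyl-3-(triethylsilyloxy)pent-4-enyl]-2-methylidenenona-5,7-dienoate (formed as its chromium alkoxide) | C=C[C@@](C)(O[Si](CC)(CC)CC)CC[C@@H](C(=C)C(=O)OC)[C@](O)(/C=C/C=C(C)C)CO[Si](C)(C)C(C)(C)C | intermediate (not isolated)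
16 | (4S,5R)-5-[(tert-butyldimethylsilyloxy)methyl]-3-methylidene-5-[(1E)-4-methylpenta-1,3-dienyl]-4-[(3S)-3-methyl-3-(triethylsilyloxy)pent-4-enyl]oxolan-2-one | C=C[C@@](C)(O[Si](CC)(CC)CC)CC[C@H]1C(=C)C(=O)O[C@@]1(/C=C/C=C(C)C)CO[Si](C)(C)C(C)(C)C | intermediate
17 | (4S,5R)-5-[(tert-butyldimethylsilyloxy)methyl]-2-methyl-3-methylidene-5-[(1E)-4-methylpenta-1,3-dienyl]-4-[(3S)-3-methyl-3-(triethylsilyloxy)pent-4-enyl]oxolan-2-ol (C2 epimers, formed as its lithium alkoxide) | C=C[C@@](C)(O[Si](CC)(CC)CC)CC[C@H]1C(=C)C(C)(O)O[C@@]1(/C=C/C=C(C)C)CO[Si](C)(C)C(C)(C)C | intermediate (not isolated)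
18 | (4S,5R,6E)-5-[(tert-butyldimethylsilyloxy)methyl]-5-hydroxy-9-methyl-4-[(3S)-3-methyl-3-(triethylsilyloxy)pent-4-enyl]-3-methylidenedeca-6,8-dien-2-one (formed as its lithium alkoxide) | C=C[C@@](C)(O[Si](CC)(CC)CC)CC[C@@H](C(=C)C(C)=O)[C@](O)(/C=C/C=C(C)C)CO[Si](C)(C)C(C)(C)C | intermediate (not isolated)
19 | 1-{(3S,4S,5R)-5-[(tert-butyldimethylsilyloxy)methyl]-5-[(1E)-4-methylpenta-1,3-dienyl]-4-[(3S)-3-methyl-3-(triethylsilyloxy)pent-4-enyl]oxolan-3-yl}ethan-1-one | C=C[C@@](C)(O[Si](CC)(CC)CC)CC[C@H]1[C@H](C(C)=O)CO[C@@]1(/C=C/C=C(C)C)CO[Si](C)(C)C(C)(C)C | intermediate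
20 | potassium 1-{(3S,4S,5R)-5-[(tert-butyldimethylsilyloxy)methyl]-5-[(1E)-4-methylpenta-1,3-dienyl]-4-[(3S)-3-methyl-3-(triethylsilyloxy)pent-4-enyl]oxolan-3-yl}ethenolate | C=C[C@@](C)(O[Si](CC)(CC)CC)CC[C@H]1[C@H](C(=C)[O-])CO[C@@]1(/C=C/C=C(C)C)CO[Si](C)(C)C(C)(C)C.[K+] | intermediate (not isolated)
21 | 1-{(3S,4S,5R)-5-[(tert-butyldimethylsilyloxy)methyl]-5-[(1E)-4-methylpenta-1,3-dienyl]-4-[(3S)-3-methyl-3-(triethylsilyloxy)pent-4-enyl]oxolan-3-yl}ethenyl trifluoromethanesulfonate | C=C[C@@](C)(O[Si](CC)(CC)CC)CC[C@H]1[C@H](C(=C)OS(=O)(=O)C(F)(F)F)CO[C@@]1(/C=C/C=C(C)C)CO[Si](C)(C)C(C)(C)C | intermediate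
22 | tert-butyl(dimethyl){[(2R,3S,4R)-3-[(3S)-3-methyl-3-(triethylsilyloxy)pent-4-enyl]-2-[(1E)-4-methylpenta-1,3-dienyl]-4-(penta-1,4-dien-2-yl)oxolan-2-yl]methoxy}silane | C=C[C@@](C)(O[Si](CC)(CC)CC)CC[C@H]1[C@H](C(=C)CC=C)CO[C@@]1(/C=C/C=C(C)C)CO[Si](C)(C)C(C)(C)C | intermediate
23 | (3S)-5-[(2R,3S,4R)-2-(hydroxymethyl)-2-[(1E)-4-methylpenta-1,3-dienyl]-4-(penta-1,4-dien-2-yl)oxolan-3-yl]-3-methylpent-1-en-3-ol | C=C[C@@](C)(O)CC[C@H]1[C@H](C(=C)CC=C)CO[C@@]1(/C=C/C=C(C)C)CO | intermediate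
24 | (1R,3aR,6Z,8S,10aS)-1-(hydroxymethyl)-8-methyl-4-methylidene-1-[(1E)-4-methylpenta-1,3-dienyl]-3,3a,4,5,8,9,10,10a-octahydro-1H-cyclonona[c]furan-8-ol | C=C1C/C=C\[C@@](C)(O)CC[C@H]2[C@H]1CO[C@@]2(/C=C/C=C(C)C)CO | intermediate
25 | octadecanoyl chloride (stearoyl chloride) | CCCCCCCCCCCCCCCCCC(=O)Cl | starting material
26 | CNP0274030.1, [(1R,3aR,6Z,8S,10aS)-8-hydroxy-8-methyl-4-methylidene-1-[(1E)-4-methylpenta-1,3-dienyl]-3,3a,4,5,8,9,10,10a-octahydro-1H-cyclonona[c]furan-1-yl]methyl octadecanoate | C=C1C/C=C\[C@@](C)(O)CC[C@H]2[C@H]1CO[C@@]2(/C=C/C=C(C)C)COC(=O)CCCCCCCCCCCCCCCCC | target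

**Step count**
Total: 12 steps. Longest linear sequence: 11 steps (1 → 2 → 4 → 6 → 8 → 16 → 19 → 21 → 22 → 23 → 24 → 26); step 5 makes the ketone partner 13 in one flask from two bought compounds.

**The three steps most likely to fail**

Step 6 (key coupling). The ketone is a slower electrophile than the aldehydes for which this allylchromium chemistry is established. The ratio at C5 depends on which ketone arm sits next to chromium, and the enantioselectivity with this substrate pair is untested. The fallback sets out from bromide 8 and returns at lactone 16. Bromide 8 is treated with Bu3SnLi (THF, −78 °C) to give the allylstannane methyl (2Z,6S)-6-methyl-2-[(tributylstannyl)methyl]-6-(triethylsilyloxy)octa-2,7-dienoate F1. F1 is a storable reagent and is added to ketone 13 under BINOL/Ti(O-i-Pr)4 catalysis. This is a Lewis-acid-catalysed allyl transfer instead of a reductive coupling, so the chiral titanium complex, not a chromium chair, selects the ketone face; such additions to ketones and enones are known to go 1,2. The hydroxy ester 15 formed this way is lactonised with DBU in toluene to give 16.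

Step 7 (lactone-to-oxolane ring switch). The 5-endo-trig closure may lose to oligomerisation, and MeLi may add to the methylene group instead of the carbonyl. The fallback sets out from lactone 16 and returns at methyl ketone 19; it forms the ring C–O bond by an SN2 closure instead of a conjugate addition. Copper-catalysed conjugate borylation of 16 (B2pin2, CuCl, NaO-t-Bu, MeOH, THF) gives the 3-(pinacolborylmethyl) lactone F2. LiAlH4 and then NaOH/H2O2 in the same flask give the triol F3, whose two hydroxymethyl arms are equivalent. TsCl (1 equiv, pyridine) gives the mono-p-toluenesulfonate F4, and KO-t-Bu closes it through the tertiary alkoxide (5-exo-tet Williamson etherification) to the 3-(hydroxymethyl)oxolane F5 as both C3 epimers. Dess–Martin oxidation followed by DBU gives the 3,4-trans aldehyde F6. MeMgBr gives the carbinol F7, and a second Dess–Martin oxidation gives 19.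

Step 11 (nine-membered ring by metathesis). Dimers may form, and the 1,1-disubstituted alkene or the diene may be drawn in to give a seven-membered ring. The fallback sets out from methyl ketone 19 and returns at diol 24; it closes the ring before the exocyclic methylene exists. Palladium-catalysed α-vinylation of 19 on the methyl side (LiN(SiMe3)2, vinyl bromide, Pd2(dba)3, Q-Phos, cold acetic acid quench) gives the allyl ketone F8. Ring-closing metathesis with the same ruthenium catalyst gives the bicyclic (Z)-cyclononenone F9. Cp2TiMe2 (toluene, 70 °C) methylenates it to the bis-silyl ether F10, and Bu4NF then gives 24.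

**Further compounds**

F1 | step 6 | methyl (2Z,6S)-6-methyl-2-[(tributylstannyl)methyl]-6-(triethylsilyloxy)octa-2,7-dienoate | C=C[C@@](C)(O[Si](CC)(CC)CC)CC/C=C(\C[Sn](CCCC)(CCCC)CCCC)C(=O)OC
F2 | step 7 | (4S,5R)-5-[(tert-butyldimethylsilyloxy)methyl]-5-[(1E)-4-methylpenta-1,3-dienyl]-4-[(3S)-3-methyl-3-(triethylsilyloxy)pent-4-enyl]-3-[(4,4,5,5-tetramethyl-1,3,2-dioxaborolan-2-yl)methyl]oxolan-2-one (C3 epimers) | C=C[C@@](C)(O[Si](CC)(CC)CC)CC[C@H]1C(CB2OC(C)(C)C(C)(C)O2)C(=O)O[C@@]1(/C=C/C=C(C)C)CO[Si](C)(C)C(C)(C)C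
F3 | step 7 | (3S,4R,5E)-4-[(tert-butyldimethylsilyloxy)methyl]-2-(hydroxymethyl)-8-methyl-3-[(3S)-3-methyl-3-(triethylsilyloxy)pent-4-enyl]nona-5,7-diene-1,4-diol | C=C[C@@](C)(O[Si](CC)(CC)CC)CC[C@@H](C(CO)CO)[C@](O)(/C=C/C=C(C)C)CO[Si](C)(C)C(C)(C)C
F4 | step 7 | mono-p-toluenesulfonate of F3 at one primary hydroxyl (C2 epimers) | C=C[C@@](C)(O[Si](CC)(CC)CC)CC[C@@H](C(CO)COS(=O)(=O)c1ccc(C)cc1)[C@](O)(/C=C/C=C(C)C)CO[Si](C)(C)C(C)(C)C
F5 | step 7 | {(4S,5R)-5-[(tert-butyldimethylsilyloxy)methyl]-5-[(1E)-4-methylpenta-1,3-dienyl]-4-[(3S)-3-methyl-3-(triethylsilyloxy)pent-4-enyl]oxolan-3-yl}methanol (C3 epimers) | C=C[C@@](C)(O[Si](CC)(CC)CC)CC[C@H]1C(CO)CO[C@@]1(/C=C/C=C(C)C)CO[Si](C)(C)C(C)(C)C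
F6 | step 7 | (3S,4S,5R)-5-[(tert-butyldimethylsilyloxy)methyl]-5-[(1E)-4-methylpenta-1,3-dienyl]-4-[(3S)-3-methyl-3-(triethylsilyloxy)pent-4-enyl]oxolane-3-carbaldehyde | C=C[C@@](C)(O[Si](CC)(CC)CC)CC[C@H]1[C@H](C=O)CO[C@@]1(/C=C/C=C(C)C)CO[Si](C)(C)C(C)(C)C
F7 | step 7 | 1-{(3S,4S,5R)-5-[(tert-butyldimethylsilyloxy)methyl]-5-[(1E)-4-methylpenta-1,3-dienyl]-4-[(3S)-3-methyl-3-(triethylsilyloxy)pent-4-enyl]oxolan-3-yl}ethan-1-ol (carbinol epimers) | C=C[C@@](C)(O[Si](CC)(CC)CC)CC[C@H]1[C@H](C(C)O)CO[C@@]1(/C=C/C=C(C)C)CO[Si](C)(C)C(C)(C)C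
F8 | step 11 | 1-{(3S,4S,5R)-5-[(tert-butyldimethylsilyloxy)methyl]-5-[(1E)-4-methylpenta-1,3-dienyl]-4-[(3S)-3-methyl-3-(triethylsilyloxy)pent-4-enyl]oxolan-3-yl}but-3-en-1-one | C=C[C@@](C)(O[Si](CC)(CC)CC)CC[C@H]1[C@H](C(=O)CC=C)CO[C@@]1(/C=C/C=C(C)C)CO[Si](C)(C)C(C)(C)C
F9 | step 11 | (1R,3aS,6Z,8S,10aS)-1-[(tert-butyldimethylsilyloxy)methyl]-8-methyl-1-[(1E)-4-methylpenta-1,3-dienyl]-8-(triethylsilyloxy)-3,3a,5,8,9,10,10a-heptahydro-1H-cyclonona[c]furan-4-one | O=C1C/C=C\[C@@](C)(O[Si](CC)(CC)CC)CC[C@H]2[C@H]1CO[C@@]2(/C=C/C=C(C)C)CO[Si](C)(C)C(C)(C)C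
F10 | step 11 | bis-silyl ether of 24: tert-butyl(dimethyl){[(1R,3aR,6Z,8S,10aS)-8-methyl-4-methylidene-1-[(1E)-4-methylpenta-1,3-dienyl]-8-(triethylsilyloxy)-3,3a,4,5,8,9,10,10a-octahydro-1H-cyclonona[c]furan-1-yl]methoxy}silane | C=C1C/C=C\[C@@](C)(O[Si](CC)(CC)CC)CC[C@H]2[C@H]1CO[C@@]2(/C=C/C=C(C)C)CO[Si](C)(C)C(C)(C)C
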